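**Retrosynthetic overview**
1. Feature: the benzene ring of coumarin unit B bears oxygen on C5, C7, C8 and C8a, and the diaryl ether carbon C8 lies between C7–O and C8a–O. C8 and C8a are therefore taken as the two carbons of an aryloxyketene obtained by O-alkylating the C8 hydroxyl of coumarin unit A.
2. 20 ⇐ 19 (fluoride desilylation) ⇐ 18 (gold-catalysed hydroarylation, C4–C4a, closes the pyranone of B last) ⇐ 16 (acylation of the single free phenol at C8a).
3. 16 ⇐ 11 + 4: benzannulation that joins C4a–C8a and C5–C6 and closes the benzene ring of B with its oxygens already differentiated.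
4. 11 ⇐ aryloxyketene 10 + 4 ([2+2], sets C7–C8); 10 ⇐ 9 ⇐ 8 ⇐ 7 ⇐ 5 + 6; 4 ⇐ acetylene 1.
5. Ring order: unit A is bought intact; then the transient cyclobutenone, the benzene ring of B, and finally the pyranone of B.

Key step: step 6

Remark on the chemistry: the target has no stereocentre and its diaryl ether rotates freely, so no configuration has to be set; 11, 13 and 15 are racemic and their centres vanish on aromatisation. 8-Hydroxy-7-methoxycoumarin is taken as a purchased compound. The silyl triflate is used in place of the chloride for O-silylation of the ynolate, and the preparation of the parent silyl ynol ether 4 (step 1) is an extension of the terminal-alkyne protocol to acetylene itself.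

**Step 1**
Reactants: 1 acetylene
Product: 4 (triisopropylsilyloxy)acetylene, via lithium acetylide 2 (not isolated), via lithium ethynolate 3 (not isolated)
Conditions: LiHMDS (2.2 equiv), t-BuOOH (1.0 equiv, anhydrous in decane), acetylene-saturated THF, −78 → 0 °C; argon purge; TIPSOTf (1.1 equiv), −78 → 0 °C; NaHCO3 wash, distil
Reagents that add atoms: tert-butyl hydroperoxide, CC(C)(C)OO; triisopropylsilyl trifluoromethanesulfonate, CC(C)[Si](C(C)C)(C(C)C)OS(=O)(=O)C(F)(F)F
Why: Electrophilic oxygen transfer from lithium tert-butyl peroxide to the acetylide gives the ynolate, which the bulky, hard silyl triflate should capture on oxygen rather than carbon (acetylide oxidation–O-silylation, the standard entry to triisopropylsilyl ynol ethers from terminal alkynes), with the hydroperoxide kept limiting under excess acetylene to suppress over-oxidation.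

**Step 2**
Reactants: 5 8-hydroxy-7-methoxy-2H-chromen-2-one; 6 tert-butyl bromoacetate
Product: 7 tert-butyl 2-[(7-methoxy-2-oxo-2H-chromen-8-yl)oxy]acetate
Conditions: K2CO3 (anhydrous), DMF, rt → 50 °C
Reagents that add atoms: none
Why: Williamson O-alkylation (SN2) of the only phenol of 5 at an unhindered primary α-bromo ester carbon, under anhydrous carbonate that leaves the lactone closed.

**Step 3**
Reactants: 7 tert-butyl 2-[(7-methoxy-2-oxo-2H-chromen-8-yl)oxy]acetate
Product: 8 2-[(7-methoxy-2-oxo-2H-chromen-8-yl)oxy]acetic acid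
Conditions: TFA/CH2Cl2 (1:3), rt
Reagents that add atoms: none
Why: Acidolysis of the tert-butyl ester (loss of isobutene through the tert-butyl cation) frees the acid without touching the aryl methyl ether or the lactone.

**Step 4**
Reactants: 8 2-[(7-methoxy-2-oxo-2H-chromen-8-yl)oxy]acetic acid
Product: 9 2-[(7-methoxy-2-oxo-2H-chromen-8-yl)oxy]acetyl chloride
Conditions: (COCl)2, cat. DMF, CH2Cl2, 0 °C → rt; evaporate, use crude
Reagents that add atoms: oxalyl chloride, ClC(=O)C(=O)Cl
Why: Vilsmeier-type activation with oxalyl chloride and catalytic DMF converts the acid into the acid chloride under non-nucleophilic conditions that the coumarin tolerates.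

**Step 5**
Reactants: 9 2-[(7-methoxy-2-oxo-2H-chromen-8-yl)oxy]acetyl chloride; 4 (triisopropylsilyloxy)acetylene
Product: 11 4-[(7-methoxy-2-oxo-2H-chromen-8-yl)oxy]-3-(triisopropylsilyloxy)cyclobut-2-en-1-one (racemic), via aryloxyketene 10 (not isolated)
Conditions: Et3N (1.3 equiv), 4 (1.5 equiv), CH2Cl2, 0 °C → rt, slow addition of 9; filter off the ammonium salt under N2, concentrate, no aqueous work-up
Reagents that add atoms: none
Why: Dehydrochlorination gives ketene 10, which is trapped in a polarised stepwise ketene–ynol ether [2+2] cycloaddition in which the nucleophilic CH carbon of 4 bonds to the ketene carbonyl carbon and the silyloxy carbon to the aryloxy carbon, so that OTIPS sits at C3 and OAr at the new sp3 carbon C4, which is formed racemic and erased in step 6.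

**Step 6**
Reactants: 11 4-[(7-methoxy-2-oxo-2H-chromen-8-yl)oxy]-3-(triisopropylsilyloxy)cyclobut-2-en-1-one; 4 (triisopropylsilyloxy)acetylene
Product: 16 8-[2-hydroxy-4,6-bis(triisopropylsilyloxy)phenoxy]-7-methoxy-2H-chromen-2-one, via vinylketene 12 (not isolated), via vinylcyclobutenone 13 (not isolated), via dienylketene 14 (not isolated), via cyclohexadienone 15 (not isolated)
Conditions: 4 (2.5 equiv), degassed toluene (0.2 M), sealed tube, 80 °C then 110 °C
Reagents that add atoms: none
Why: Heating opens 11 by conrotatory 4π electrocyclic ring opening, the C4 aryloxy donor rotating outward, to vinylketene 12, whose ketene C=C adds 4 in a polarised [2+2] step (alkyne CH carbon to ketene carbonyl carbon) to give vinylcyclobutenone 13; reversible 4π opening of 13 gives dienylketene 14, and 6π electrocyclisation followed by tautomerisation of dienone 15 delivers phenol 16. The closest known reaction is the Danheiser benzannulation of cyclobutenones with silyl ynol ethers, applied here to a 4-aryloxy-3-silyloxy cyclobutenone. The six-membered carbocycle (benzene ring of B) is closed by the disrotatory 6π electrocyclisation that re-forms C8–C8a, after the cycloaddition has made the two new skeletal bonds C4a–C8a and C5–C6. No stereocentre survives: the centres of 11, 13 and 15 are racemic and disappear on aromatisation, and outward rotation of the aryloxy group leaves hydrogen on the inside of the triene terminus so that ring closure is not hindered. The step needs [2+2] rather than [4+2] union, with the alkyne CH carbon on the ketene carbonyl carbon; the donor oxygen of the ynol ether and the electrophilic ketene carbon secure this polarity, which leaves the only free hydroxyl at C8a and the silyl ethers at C5 and C7. The temperature is held at or below 110 °C so that 4 does not isomerise to the silylketene.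

**Step 7**
Reactants: 16 8-[2-hydroxy-4,6-bis(triisopropylsilyloxy)phenoxy]-7-methoxy-2H-chromen-2-one; 17 propiolic acid
Product: 18 2-[(7-methoxy-2-oxo-2H-chromen-8-yl)oxy]-3,5-bis(triisopropylsilyloxy)phenyl prop-2-ynoate
Conditions: DCC (1.3 equiv), DMAP (5 mol %), CH2Cl2, −20 → 0 °C
Reagents that add atoms: none
Why: Carbodiimide (Steglich-type) esterification acylates the single free phenol at C8a, with low temperature and only catalytic DMAP limiting conjugate addition to the propiolate.

**Step 8**
Reactants: 18 2-[(7-methoxy-2-oxo-2H-chromen-8-yl)oxy]-3,5-bis(triisopropylsilyloxy)phenyl prop-2-ynoate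
Product: 19 7-methoxy-8-{[2-oxo-5,7-bis(triisopropylsilyloxy)-2H-chromen-8-yl]oxy}-2H-chromen-2-one
Conditions: [JohnPhosAu(MeCN)]SbF6 (5 mol %), CH2Cl2, rt
Reagents that add atoms: none
Why: Cationic gold(I) π-activation of the ynoate triggers 6-endo-dig intramolecular hydroarylation (Friedel–Crafts-type attack, then protodeauration) at C4a, the only free position ortho to the ester oxygen and activated by the ortho and para silyloxy groups, closing the pyranone of B.

**Step 9**
Reactants: 19 7-methoxy-8-{[2-oxo-5,7-bis(triisopropylsilyloxy)-2H-chromen-8-yl]oxy}-2H-chromen-2-one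
Product: 20 5,7-dihydroxy-8-[(7-methoxy-2-oxo-2H-chromen-8-yl)oxy]-2H-chromen-2-one
Conditions: TBAF (2.5 equiv), AcOH (3 equiv), THF, 0 °C; work-up at pH 4
Reagents that add atoms: none
Why: Fluoride cleaves both aryl Si–O bonds (driven by the Si–F bond), and acetic acid buffering keeps both lactones closed and the phloroglucinol-type phenols protonated.

**Compound list**
1 | acetylene | C#C | starting material
2 | lithium acetylide | [Li]C#C | intermediate
3 | lithium ethynolate | [Li]OC#C | intermediate
4 | (triisopropylsilyloxy)acetylene | C#CO[Si](C(C)C)(C(C)C)C(C)C | intermediate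
5 | 8-hydroxy-7-methoxy-2H-chromen-2-one (daphnetin 7-methyl ether) | COc1ccc2ccc(=O)oc2c1O | starting material
6 | tert-butyl bromoacetate | CC(C)(C)OC(=O)CBr | starting material
7 | tert-butyl 2-[(7-methoxy-2-oxo-2H-chromen-8-yl)oxy]acetate | COc1ccc2ccc(=O)oc2c1OCC(=O)OC(C)(C)C | intermediate
8 | 2-[(7-methoxy-2-oxo-2H-chromen-8-yl)oxy]acetic acid | COc1ccc2ccc(=O)oc2c1OCC(=O)O | intermediate
9 | 2-[(7-methoxy-2-oxo-2H-chromen-8-yl)oxy]acetyl chloride | COc1ccc2ccc(=O)oc2c1OCC(=O)Cl | intermediate
10 | [(7-methoxy-2-oxo-2H-chromen-8-yl)oxy]ketene | COc1ccc2ccc(=O)oc2c1OC=C=O | intermediate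
11 | 4-[(7-methoxy-2-oxo-2H-chromen-8-yl)oxy]-3-(triisopropylsilyloxy)cyclobut-2-en-1-one (racemic) | COc1ccc2ccc(=O)oc2c1OC1C(=O)C=C1O[Si](C(C)C)(C(C)C)C(C)C | intermediate
12 | (Z)-4-[(7-methoxy-2-oxo-2H-chromen-8-yl)oxy]-3-(triisopropylsilyloxy)buta-1,3-dien-1-one | COc1ccc2ccc(=O)oc2c1O/C=C(O[Si](C(C)C)(C(C)C)C(C)C)/C=C=O | intermediate
13 | 4-{(Z)-2-[(7-methoxy-2-oxo-2H-chromen-8-yl)oxy]-1-(triisopropylsilyloxy)ethenyl}-3-(triisopropylsilyloxy)cyclobut-2-en-1-one (racemic) | COc1ccc2ccc(=O)oc2c1O/C=C(O[Si](C(C)C)(C(C)C)C(C)C)/C1C(=O)C=C1O[Si](C(C)C)(C(C)C)C(C)C | intermediate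
14 | (3E,5Z)-6-[(7-methoxy-2-oxo-2H-chromen-8-yl)oxy]-3,5-bis(triisopropylsilyloxy)hexa-1,3,5-trien-1-one | COc1ccc2ccc(=O)oc2c1O/C=C(O[Si](C(C)C)(C(C)C)C(C)C)/C=C(O[Si](C(C)C)(C(C)C)C(C)C)\C=C=O | intermediate
15 | 6-[(7-methoxy-2-oxo-2H-chromen-8-yl)oxy]-3,5-bis(triisopropylsilyloxy)cyclohexa-2,4-dien-1-one (racemic) | COc1ccc2ccc(=O)oc2c1OC1C(=O)C=C(O[Si](C(C)C)(C(C)C)C(C)C)C=C1O[Si](C(C)C)(C(C)C)C(C)C | intermediate
16 | 8-[2-hydroxy-4,6-bis(triisopropylsilyloxy)phenoxy]-7-methoxy-2H-chromen-2-one | COc1ccc2ccc(=O)oc2c1Oc1c(O)cc(O[Si](C(C)C)(C(C)C)C(C)C)cc1O[Si](C(C)C)(C(C)C)C(C)C | intermediate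
17 | propiolic acid | C#CC(=O)O | starting material
18 | 2-[(7-methoxy-2-oxo-2H-chromen-8-yl)oxy]-3,5-bis(triisopropylsilyloxy)phenyl prop-2-ynoate | COc1ccc2ccc(=O)oc2c1Oc1c(OC(=O)C#C)cc(O[Si](C(C)C)(C(C)C)C(C)C)cc1O[Si](C(C)C)(C(C)C)C(C)C | intermediate
19 | 7-methoxy-8-{[2-oxo-5,7-bis(triisopropylsilyloxy)-2H-chromen-8-yl]oxy}-2H-chromen-2-one | COc1ccc2ccc(=O)oc2c1Oc1c(O[Si](C(C)C)(C(C)C)C(C)C)cc(O[Si](C(C)C)(C(C)C)C(C)C)c2ccc(=O)oc12 | intermediate
20 | 5,7-dihydroxy-8-[(7-methoxy-2-oxo-2H-chromen-8-yl)oxy]-2H-chromen-2-one | COc1ccc2ccc(=O)oc2c1Oc1c(O)cc(O)c2ccc(=O)oc12 | target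

**Totals**
Total step count: 9. Longest linear sequence: 8 steps (5 → 20, steps 2–9); step 1 supplies 4 for steps 5 and 6.

**Steps most likely to fail**

Step 6 (key step). The aryloxy vinylketene may be lost to dimerisation or decomposition before the alkyne traps it, the ketene–alkyne union may take the [4+2] course, or the silyl ynol ether may rearrange to the silylketene at the reaction temperature. The fallback abandons the cyclobutenone and builds the differentiated ring-B phenol by C–O coupling and Dakin oxidation; it sets out from 5 and comes back to the route at 20. Phenol 5 would be coupled under copper catalysis (Ullmann-type diaryl ether synthesis: CuI, N,N-dimethylglycine, Cs2CO3, dioxane, 100 °C) with 2-bromo-3,5-bis(benzyloxy)benzaldehyde F1, made by NBS bromination of purchased 3,5-bis(benzyloxy)benzaldehyde, to give 3,5-bis(benzyloxy)-2-[(7-methoxy-2-oxo-2H-chromen-8-yl)oxy]benzaldehyde F2. Baeyer–Villiger (Dakin-type) oxidation with mCPBA should give the aryl formate F3, and brief methanolysis the phenol 8-[2,4-bis(benzyloxy)-6-hydroxyphenoxy]-7-methoxy-2H-chromen-2-one F4, which has its only free hydroxyl at C8a as 16 does, but benzyl ethers at C5 and C7. F4 would then be esterified as in step 7 to the propiolate F5, cyclised as in step 8 to 5,7-bis(benzyloxy)-8-[(7-methoxy-2-oxo-2H-chromen-8-yl)oxy]-2H-chromen-2-one F6, and debenzylated with BCl3 and pentamethylbenzene in CH2Cl2 at −78 °C, which spares the aryl methyl ether, to give 20.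

Step 1. Oxygen transfer to the parent acetylide may be incomplete because monolithium acetylide disproportionates on warming, or the unsubstituted ynolate may be over-oxidised, so that little ynolate is present at the silylation stage. The fallback generates the same ynolate by cleavage of an ester dianion; it does not set out from 1 but from purchased ethyl bromoacetate (CCOC(=O)CBr), and it comes back to the route at 3. Deprotonation with LiHMDS in THF at −78 °C would give the lithium enolate of ethyl bromoacetate F7; bromine–lithium exchange with t-BuLi (2 equiv) gives the dilithiated ester (ester dianion) F8, which expels lithium ethoxide on warming to 0 °C to leave lithium ethynolate 3, silylated with TIPSOTf as in step 1 to give 4.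

Step 7. Conjugate addition of the electron-rich phenol to the activated propiolate, N-acylurea formation and oligomerisation of propiolic acid may outrun O-acylation of the ortho-substituted phenol. The fallback installs the pyranone by formylation and olefination instead of acylation and hydroarylation; it sets out from 16 and comes back to the route at 19, so it also replaces step 8. Magnesium-mediated ortho-formylation (MgCl2, Et3N, paraformaldehyde, MeCN, 75 °C) at C4a, the only free ortho carbon, would give 2-hydroxy-3-[(7-methoxy-2-oxo-2H-chromen-8-yl)oxy]-4,6-bis(triisopropylsilyloxy)benzaldehyde F9. Z-selective Horner–Wadsworth–Emmons olefination with ethyl (diphenoxyphosphoryl)acetate and NaH in THF (−78 → 0 °C) gives ethyl (2Z)-3-{2-hydroxy-3-[(7-methoxy-2-oxo-2H-chromen-8-yl)oxy]-4,6-bis(triisopropylsilyloxy)phenyl}prop-2-enoate F10, which should lactonise in the flask to 19.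

**Further compounds**
F1 | step 6 | 2-bromo-3,5-bis(benzyloxy)benzaldehyde | O=Cc1cc(OCc2ccccc2)cc(OCc2ccccc2)c1Br
F2 | step 6 | 3,5-bis(benzyloxy)-2-[(7-methoxy-2-oxo-2H-chromen-8-yl)oxy]benzaldehyde | O=Cc1cc(OCc2ccccc2)cc(OCc2ccccc2)c1Oc1c(OC)ccc2ccc(=O)oc12
F3 | step 6 | 3,5-bis(benzyloxy)-2-[(7-methoxy-2-oxo-2H-chromen-8-yl)oxy]phenyl formate | O=COc1cc(OCc2ccccc2)cc(OCc2ccccc2)c1Oc1c(OC)ccc2ccc(=O)oc12
F4 | step 6 | 8-[2,4-bis(benzyloxy)-6-hydroxyphenoxy]-7-methoxy-2H-chromen-2-one | Oc1cc(OCc2ccccc2)cc(OCc2ccccc2)c1Oc1c(OC)ccc2ccc(=O)oc12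
F5 | step 6 | 3,5-bis(benzyloxy)-2-[(7-methoxy-2-oxo-2H-chromen-8-yl)oxy]phenyl prop-2-ynoate | C#CC(=O)Oc1cc(OCc2ccccc2)cc(OCc2ccccc2)c1Oc1c(OC)ccc2ccc(=O)oc12
F6 | step 6 | 5,7-bis(benzyloxy)-8-[(7-methoxy-2-oxo-2H-chromen-8-yl)oxy]-2H-chromen-2-one | COc1ccc2ccc(=O)oc2c1Oc1c(OCc2ccccc2)cc(OCc2ccccc2)c2ccc(=O)oc12
F7 | step 1 | lithium enolate of ethyl bromoacetate | [Li]OC(OCC)=CBr
F8 | step 1 | dilithiated ethyl acetate (ester dianion) | [Li]C=C(O[Li])OCC
F9 | step 7 | 2-hydroxy-3-[(7-methoxy-2-oxo-2H-chromen-8-yl)oxy]-4,6-bis(triisopropylsilyloxy)benzaldehyde | O=Cc1c(O)c(Oc2c(OC)ccc3ccc(=O)oc23)c(O[Si](C(C)C)(C(C)C)C(C)C)cc1O[Si](C(C)C)(C(C)C)C(C)C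
F10 | step 7 | ethyl (2Z)-3-{2-hydroxy-3-[(7-methoxy-2-oxo-2H-chromen-8-yl)oxy]-4,6-bis(triisopropylsilyloxy)phenyl}prop-2-enoate | CCOC(=O)/C=C\c1c(O)c(Oc2c(OC)ccc3ccc(=O)oc23)c(O[Si](C(C)C)(C(C)C)C(C)C)cc1O[Si](C(C)C)(C(C)C)C(C)C
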